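**Time and rate.** The flask is read at 6.0 h, with the gas held, and the question is how much target has formed by then from a smaller charge than in either earlier run.

in all of them: gas 31 mM (held)
- autumn: solid substrate 0.070 M; run made earlier
- winter: solid substrate 0.11 M; run made earlier
- flask: solid substrate 0.050 M; time 6.0 h

- autumn (time / h: target / %, solid product / %): 0.333: 0.1, 0; 0.833: 4.6, 1.2; 1.50: 13.3, 0; 2.50: 19.7, 0; 4.00: 31.3, 0.8
- winter (time / h: target / %, solid product / %): 0.667: 2.6, 0; 1.33: 7.6, 0; 2.00: 10.8, 0; 3.00: 14.7, 0; 4.00: 20.8, 0.1

(each reading ± 1 percentage point)

- target is meant together with its solid product
- solid, in amounts per volume of the solution: solid substrate, solid product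
- the analysis behind the earlier runs scatters by 1 percentage point, standard deviation
- at the start none of the solid substrate is in solution
- at the start none of the gas is in solution
- dissolved substrate means what is dissolved; the solid is not counted in it

* the target and solid product together standing at 6.0 h, as a percentage of the solid substrate charged
* concentration of dissolved substrate in solution at 6.0 h, in percent of saturation

**Frozen rate.** Counted in mM rather than percent, target with its solid product nearly coincides at 4.00 h: autumn 21.9 mM, winter 22.9 mM, from different charges. Read as apparent zero order in the solid charged, the yield of the flask is reckoned here as a rate times the time, divided by the charge.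

**The bracket.** The charge caps y at 100%. Two rate readings, each with its scatter, tighten this by hand, as estimates and not as strict bounds. The winter mean from zero, 5.72 mM h⁻¹, gives the upper end, 68.6%. The late autumn slope, 5.04 mM h⁻¹, gives the lower end, 60.5%. Midway stands 5.38 mM h⁻¹, the frozen production rate, target with solid product formed per hour and per volume, and this reckoning commits to 64.6%. The readings bracket [dissolved substrate] only between zero and saturation.

**The forecast.** The forecast stands inside the bracket at 65% and puts [dissolved substrate] at 90% of saturation: “The solution stays saturated, and reaction in solution, not dissolution, sets the pace.”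

**The result.** The flask gives 65.5%, inside the bracket, but [dissolved substrate] stands at 0.503% of saturation.

    solid substrate ⇌ dissolved substrate, rate k1*(cs1 - [dissolved substrate]) while solid is left; crystals form when [dissolved substrate] > cs1 (solubility = 1.90 mM, k = 8.02 × 10⁻⁴ s⁻¹)
    gas ⇌ partner, rate k2*(csat - [partner]) (kL = 0.00233 s⁻¹)
    solid product ⇌ target, rate k3*(cs3 - [target]) while solid is left; crystals form when [target] > cs3 (solubility = 24.0 mM, k = 0.0717 s⁻¹)
    dissolved substrate + partner → target (k = 5.23 M⁻¹ s⁻¹)

The dissolution coefficient times the saturation concentration of dissolved substrate is 5.49 mM h⁻¹, close to the carried rate, while the solution of the flask holds 0.0192% of the charge at 0.600 h and 0.0191% at 6.00 h. The same flask read at 1.5 h reckons to 16.1% with the carried rate. That neighbouring flask gives 16.3%, with 83.6% still standing as solid substrate.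

All runs were computed for an exercise; the scatter is artificial.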